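**Retrosynthetic overview**
- The only strategic bond is the ester alkyl C–O bond. It is made last, by adding the carboxylic O–H of the unprotected hydroxy acid across a terminal C25 alkene in the anti-Markovnikov sense.
- The C25 alkene comes from a copper-catalysed alkyl–allyl coupling of a C22 bromide with a C3 Grignard reagent (22 + 3 = 25 carbons).
- No ring is formed at any stage; the benzene ring is bought intact and the phenol is carried unprotected.

Assumption: the target has no stereocentre and no double-bond geometry, so the achiral compound as drawn is the single species required.

**Step 1**
Reactants: 1 1-bromodocosane; 2 allylmagnesium bromide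
Product: 3 pentacos-1-ene
Conditions: Li2CuCl4 (3 mol%), Grignard reagent in excess as Et2O solution, THF/Et2O, 0 °C to 40 °C, 12 h
Reagents that add atoms: none
Why: Kochi-type copper-catalysed sp3–sp3 cross-coupling of an unhindered primary C22 alkyl bromide with the C3 allyl Grignard reagent gives the C25 terminal alkene cleanly, there is no other functional group to interfere, and no stereocentre is formed.

**Step 2**
Reactants: 3 pentacos-1-ene; 4 3-(4-hydroxyphenyl)propanoic acid
Product: 5 pentacosyl 3-(4-hydroxyphenyl)propanoate
Conditions: acid in twofold excess, Ni(cod)2 (10 mol%), 6,6'-dimethyl-2,2'-bipyridine (12 mol%), [Ir(dF(CF3)ppy)2(dtbbpy)]PF6 (1 mol%), 1,4-dioxane, 450 nm LEDs, 40 °C, Ar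
Reagents that add atoms: none
Why: Proposed new method: a redox-neutral nickel-hydride/photoredox anti-Markovnikov hydroacyloxylation with no co-product, in which zerovalent nickel is protonated by the carboxylic acid (pKa about 4.7; the phenol, pKa about 10, is too weak to compete and is not oxidised by the excited photocatalyst) to a divalent nickel hydride carboxylate, the hindered bipyridine steers 1,2-insertion and chain-walking to the least hindered primary alkylnickel, the excited iridium photocatalyst oxidises this to a trivalent alkylnickel carboxylate that undergoes C(sp3)–O reductive elimination, and the reduced photocatalyst returns monovalent nickel to the zerovalent state, so the light-driven C–O step makes the linear ester a kinetic sink even for isomerised alkene; the closest known reaction types are nickel-hydride anti-Markovnikov hydroamination of unactivated alkenes and nickel/photoredox C(sp2)–O coupling of aryl halides with carboxylic acids, and no stereocentre is formed.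

**Compound list**
1 | 1-bromodocosane (unbranched C22 primary bromide) | CCCCCCCCCCCCCCCCCCCCCCBr | starting material
2 | allylmagnesium bromide (prop-2-en-1-ylmagnesium bromide) | C=CC[Mg]Br | starting material
3 | pentacos-1-ene (unbranched C25 terminal alkene, achiral) | CCCCCCCCCCCCCCCCCCCCCCCC=C | intermediate
4 | 3-(4-hydroxyphenyl)propanoic acid (phloretic acid, achiral) | OC(=O)CCc1ccc(O)cc1 | starting material
5 | pentacosyl 3-(4-hydroxyphenyl)propanoate (achiral) | CCCCCCCCCCCCCCCCCCCCCCCCCOC(=O)CCc1ccc(O)cc1 | target

**Step count and risks**
Total step count: 2. Longest linear sequence: 2 (1 → 3 → 5).

The route has only two steps, so both are ranked here, most likely to fail first.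

Risk 1, step 2 (the proposed new method). Likely failure modes are alkene isomerisation without C–O bond formation, protonolysis of the alkylnickel to pentacosane, formation of the branched (Markovnikov) ester, or no reductive elimination at all. The fallback uses known chemistry, sets out from 3 and comes back to the route at 5. Alkene 3 is hydroborated with 9-BBN (slight excess, THF, rt to 60 °C) to give 9-pentacosyl-9-borabicyclo[3.3.1]nonane F2, which is not isolated. F2 is oxidised with aqueous NaOH/H2O2 (0 °C to 50 °C) to pentacosan-1-ol F3, with terminal selectivity above 99%. F3 and 4 (slight excess) are then joined by Fischer esterification (TsOH·H2O 5 mol%, toluene, Dean–Stark reflux). Only the aliphatic alcohol is acylated, because phenols do not esterify under acid-catalysed equilibrium conditions. Excess 4 is removed with aqueous NaHCO3 and 5 is crystallised.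

Risk 2, step 1. Likely failure modes are sluggish coupling of the waxy, poorly soluble bromide, loss of 2 by homocoupling to hexa-1,5-diene, and some tetratetracontane or elimination product. The fallback reverses the polarity of the coupling, sets out from 1 and comes back to the route at 3. Bromide 1 is converted with Mg turnings (THF, 50 °C) into docosylmagnesium bromide F1. F1 is added to allyl bromide (excess) with CuI (2 mol%) in THF at 0 °C to rt. Allyl bromide is a far better electrophile than a primary alkyl bromide, so the C22–C23 bond no longer depends on an alkyl–alkyl cross-coupling, and 3 is isolated by filtration through silica in hexanes.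

**Further compounds**
F1 | step 1 | docosylmagnesium bromide | CCCCCCCCCCCCCCCCCCCCCC[Mg]Br
F2 | step 2 | 9-pentacosyl-9-borabicyclo[3.3.1]nonane | CCCCCCCCCCCCCCCCCCCCCCCCCB1C2CCCC1CCC2
F3 | step 2 | pentacosan-1-ol | CCCCCCCCCCCCCCCCCCCCCCCCCO
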